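All runs are simulated for an exercise, noise included.

**The clock.** The time of reading, 20 min, says little until I count it in lifetimes of the free monomer, a lifetime being the time in which c(free monomer) falls by the factor e. This treats the fall as pseudo-first-order, the same share lost in each equal stretch, and I assume the lifetime ignores c(free monomer), though birch and oak differ in it.

| flask | free monomer | initiator | temperature | remark | time |
|---|---|---|---|---|---|
| birch | 0.40 M | 4 mM | 80 °C | run made earlier |  |
| oak | 0.60 M | 4 mM | 98 °C | run made earlier |  |
| teal | 0.80 M | 4.0 mM | 85 °C |  | 20 min |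
| amber | 0.80 M | 4.0 mM | 110 °C |  | 20 min |

- birch (time / min: monomer in chains / %, free monomer / %): 3.00: 20.7, 79.5; 6.00: 35.6, 61.5; 10.0: 54.2, 46.3; 12.0: 60.1, 41.2; 15.0: 67.0, 29.7
- oak (time / min: monomer in chains / %, free monomer / %): 1.50: 29.3, 69.6; 3.00: 50.4, 47.7; 5.00: 67.9, 30.5; 6.00: 74.2, 23.0; 8.00: 84.4, 14.0

(each reading ± 1 percentage point)

- the best flask by amount of monomer in chains, in percent of the free monomer charged; "all alike" if 1.5 percentage points covers them all (teal / amber / all alike)
- amount of monomer in chains at the end, in percent of the free monomer charged, teal
- amount of monomer in chains at the end, in percent of the free monomer charged, amber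



**Two lifetimes.** Birch at 10.0 min and oak at 3.00 min hold similar free monomer, 46.3% and 47.7%, so I compare them there. Birch's lifetime comes to 13.0 min and oak's to 4.05 min.

**Teal.** I take the logarithm of the lifetime as straight in temperature, which gives teal 9.40 min. So 20 min is 2.13 lifetimes, leaving 11.9% free monomer.

**Amber.** The same line, stretched past oak to 110 °C, gives 1.86 min as the free-monomer lifetime in amber. Its 20 min is then 10.8 lifetimes, leaving 0.00220%.

**The weak link.** So far I count every monomer lost as in chains, and that closed balance is my zero. The readings, each with a scatter of 1 percentage point, fall short of it on average by 0.84 points in birch and 1.8 points in oak. I give teal oak's gap, which makes 86.3% in chains. Amber is hotter and richer than oak, so I multiply oak's gap once more by the step from birch to oak, 2.14, which makes 96.1%.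

**The forecast.** It names amber, with 87% for teal (83% to 91%) and 98% for amber (92% to 100%), adding: “Unseen initiator burn-out or a small equilibrium monomer could hold it a few percent lower”. Its amber figure stands higher than mine.

**The result.** Teal gives 85.2% and amber 93.9%, so amber leads by 8.7 points, more than the margin of 1.5 points. Both stand within the forecast's ranges.

    free monomer + growing radical → monomer in chains + growing radical, rate k1*[growing radical]*[free monomer] (k = 1.50 × 10⁵ M⁻¹ s⁻¹, Ea = 17.0 kJ mol⁻¹)
    free monomer + initiating radical → growing radical + monomer in chains (k = 3.10 × 10⁶ M⁻¹ s⁻¹, Ea = 22.0 kJ mol⁻¹)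
    2 free monomer → self-condensation product (k = 6.60 × 10⁻⁴ M⁻¹ s⁻¹, Ea = 96.0 kJ mol⁻¹)
    2 growing radical → dead chain (k = 1.10 × 10⁸ M⁻¹ s⁻¹, Ea = 16.0 kJ mol⁻¹)
    initiator → 2 initiating radical (k = 7.80 × 10⁻⁵ s⁻¹, Ea = 120 kJ mol⁻¹)
    (constants at 110 °C)

**The neighbour.** At 20 min amber holds 6.10% self-condensation product, counted by its monomer, beside 93.9% monomer in chains, which is above the forecast's low end of 92%. After my 10.8 lifetimes of 1.86 min, amber's free monomer stands at 0%. The same amber read at 5.0 min has had 2.69 lifetimes, so I reckon 6.80% free monomer, and that flask holds 8.23%. It has 85.7% monomer in chains and already 6.05% self-condensation product.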